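**Plan**
Rings: A and F are the outer 2,4,6-trihydroxyphenyl rings (C1 = biaryl carbon), B and D the phloroglucinol rings carrying them, C the central ring (ether oxygens on C1, C2, C3; hydroxyl on C5), and E the 3,4,5-trihydroxyphenyl ring on the C2 oxygen of ring C.
Cuts, in retrosynthetic order: (i) thirteen O–Me bonds in place of O–H; (ii) the C–O bonds at C4 of ring A, C4 of ring F and C5 of ring C, back to C–H; these are the only oxygenated carbons with a C–H on both sides, and in the deoxy skeleton every other aromatic C–H has an ortho substituent; (iii) the biaryl bonds A–B and F–D; (iv) the two ether bonds from ring C to rings B and D; (v) the ether bond from ring C to ring E.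
Forward order: ring E is joined to a protected ring C (Ullmann); rings B and D are attached together by SNAr on an ortho-fluorobenzaldehyde whose formyl carbon is then exchanged for oxygen (Dakin); rings A and F are added by a twofold Suzuki coupling; the three C–H bonds are oxidised in one operation; the methyl ethers are cleaved. No ring is built in the route.
Stereochemistry: the target has no stereocentre, and both biaryl axes carry a symmetric ring (A or F), so no atropisomers can form.

Key step: step 10

Remark: 1,3-bis(methoxymethoxy)benzene (1) is assumed to be a catalogue compound; if not, it is one step from resorcinol and chloromethyl methyl ether.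

**Step 1**
Reactants: 1 1,3-bis(methoxymethoxy)benzene
Product: 4 2,6-bis(methoxymethoxy)phenol, via 2-lithio-1,3-bis(methoxymethoxy)benzene 2 (not isolated), via lithium aryltrimethoxyborate 3 (not isolated)
Conditions: n-BuLi, THF, 0 °C; B(OMe)3, −78 °C to rt; AcOH, 30% H2O2, 0 °C to rt
Reagents that add atoms: n-butyllithium, CCCC[Li] (lithium of 2); trimethyl borate, COB(OC)OC (boron and methoxy groups of 3); hydrogen peroxide, OO (phenol oxygen of 4)
Why: Directed ortho-metalation: the two OMOM groups together acidify and chelate C2, so lithiation should occur only there, and borylation followed by peroxide oxidation (aryl shift from boron to oxygen) turns the C–Li bond into the phenol.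

**Step 2**
Reactants: 4 2,6-bis(methoxymethoxy)phenol; 5 5-iodo-1,2,3-trimethoxybenzene
Product: 6 1,3-bis(methoxymethoxy)-2-(3,4,5-trimethoxyphenoxy)benzene
Conditions: CuI (10 mol%), picolinic acid (20 mol%), K3PO4, DMSO, 90 °C
Reagents that add atoms: none
Why: Ullmann-type diaryl ether synthesis with CuI/picolinic acid, a system suited to doubly ortho-substituted phenols; iodide 5 has no ortho substituent, so the hindered monovalent copper phenoxide can still add the C–I bond and eliminate the C–O bond.

**Step 3**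
Reactants: 6 1,3-bis(methoxymethoxy)-2-(3,4,5-trimethoxyphenoxy)benzene
Product: 7 2-(3,4,5-trimethoxyphenoxy)benzene-1,3-diol
Conditions: HCl (cat.), MeOH, 50 °C
Reagents that add atoms: none
Why: Acid-catalysed acetal exchange with the solvent removes both MOM groups as dimethoxymethane, while aryl methyl ethers and the diaryl ether are inert to dilute acid.

**Step 4**
Reactants: 8 3,5-dimethoxybenzaldehyde
Product: 9 2-fluoro-3,5-dimethoxybenzaldehyde
Conditions: Selectfluor (1.05 equiv), MeCN, 0 °C to rt
Reagents that add atoms: Selectfluor [1-(chloromethyl)-4-fluoro-1,4-diazoniabicyclo[2.2.2]octane bis(tetrafluoroborate)], F[N+]12CC[N+](CCl)(CC1)CC2.F[B-](F)(F)F.F[B-](F)(F)F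
Why: Electrophilic aromatic fluorination should take C2, which is para to one methoxy group and ortho to the other and less crowded than C4 between the two methoxy groups; near-stoichiometric reagent limits formation of the 2,6-difluoride, which is removed by chromatography.

**Step 5**
Reactants: 9 2-fluoro-3,5-dimethoxybenzaldehyde
Product: 10 2-bromo-6-fluoro-3,5-dimethoxybenzaldehyde
Conditions: NBS, MeCN, rt
Reagents that add atoms: N-bromosuccinimide, O=C1CCC(=O)N1Br
Why: Electrophilic aromatic bromination should take the remaining position of the same type (C6, para to one methoxy group and ortho to the other), as 3,5-dimethoxybenzaldehyde itself is halogenated next to the formyl group and not between the methoxy groups.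

**Step 6**
Reactants: 7 2-(3,4,5-trimethoxyphenoxy)benzene-1,3-diol; 10 2-bromo-6-fluoro-3,5-dimethoxybenzaldehyde (2.4 equiv; two molecules are incorporated)
Product: 11 6,6'-{[2-(3,4,5-trimethoxyphenoxy)-1,3-phenylene]bis(oxy)}bis(2-bromo-3,5-dimethoxybenzaldehyde)
Conditions: Cs2CO3, DMA, 100 °C
Reagents that add atoms: none
Why: Twofold nucleophilic aromatic substitution (SNAr): the ortho-formyl group stabilises the Meisenheimer adduct at the C–F carbon, and fluoride leaves far faster than the bromide on the other side of the aldehyde, so each of the two caesium phenoxides of 7 should displace the fluoride of one molecule of 10 only.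

**Step 7**
Reactants: 11 6,6'-{[2-(3,4,5-trimethoxyphenoxy)-1,3-phenylene]bis(oxy)}bis(2-bromo-3,5-dimethoxybenzaldehyde)
Product: 13 6,6'-{[2-(3,4,5-trimethoxyphenoxy)-1,3-phenylene]bis(oxy)}bis(2-bromo-3,5-dimethoxyphenol), via bis(aryl formate) 12 (not isolated)
Conditions: mCPBA (2.5 equiv), CH2Cl2, 0 °C to rt; then K2CO3 (cat.), MeOH, rt
Reagents that add atoms: meta-chloroperoxybenzoic acid (2 equiv consumed, one oxygen per aldehyde), O=C(OO)c1cccc(Cl)c1
Why: Dakin-type Baeyer–Villiger oxidation: the peracid adds to each aldehyde and the aryl group, made electron-rich at the migrating carbon by the ortho aryloxy substituent, should shift to oxygen to give the formate, which methanolysis cleaves; because bromine is already in place, no halogenation is needed later in the presence of the electron-rich ring E.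

**Step 8**
Reactants: 13 6,6'-{[2-(3,4,5-trimethoxyphenoxy)-1,3-phenylene]bis(oxy)}bis(2-bromo-3,5-dimethoxyphenol)
Product: 14 1,3-bis(3-bromo-2,4,6-trimethoxyphenoxy)-2-(3,4,5-trimethoxyphenoxy)benzene
Conditions: MeI (3 equiv), K2CO3, DMF, rt to 40 °C
Reagents that add atoms: iodomethane (2 equiv incorporated, one methyl per phenol), CI
Why: Williamson methylation (SN2 of the two phenoxides on MeI) is routine even for phenols flanked by bromine and an aryloxy group.

**Step 9**
Reactants: 14 1,3-bis(3-bromo-2,4,6-trimethoxyphenoxy)-2-(3,4,5-trimethoxyphenoxy)benzene; 15 2,6-dimethoxyphenylboronic acid (3.0 equiv, added in portions; two molecules are incorporated, one at each C–Br bond)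
Product: 16 1,3-bis[3-(2,6-dimethoxyphenyl)-2,4,6-trimethoxyphenoxy]-2-(3,4,5-trimethoxyphenoxy)benzene
Conditions: Pd(OAc)2 (10 mol%), SPhos (20 mol%), K3PO4, toluene/H2O 10:1, 100 °C
Reagents that add atoms: none
Why: Twofold Suzuki–Miyaura coupling with the bulky, electron-rich SPhos ligand, a system suited to tetra-ortho-substituted biaryls; zerovalent palladium inserts into each of the two C–Br bonds of 14, each lying between two methoxy groups, and each arylpalladium bromide takes its 2,6-dimethoxyphenyl group from a separate molecule of 15, the excess of which offsets protodeboronation.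

**Step 10**
Reactants: 16 1,3-bis[3-(2,6-dimethoxyphenyl)-2,4,6-trimethoxyphenoxy]-2-(3,4,5-trimethoxyphenoxy)benzene
Product: 18 3,5-bis[3-(4-hydroxy-2,6-dimethoxyphenyl)-2,4,6-trimethoxyphenoxy]-4-(3,4,5-trimethoxyphenoxy)phenol, via tris(pinacol boronate) 17 (not isolated)
Conditions: [Ir(OMe)(cod)]2 (5 mol%), 4,4'-di-tert-butyl-2,2'-bipyridine (10 mol%), B2pin2 (4.5 equiv), THF, 80 °C (sealed tube); then aq NaOH, 30% H2O2, 0 °C to rt
Reagents that add atoms: bis(pinacolato)diboron (3 equiv consumed, one boronate group each to 17), CC1(C)OB(OC1(C)C)B1OC(C)(C)C(C)(C)O1; hydrogen peroxide (3 equiv consumed, the three phenol oxygens of 18), OO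
Why: [Ir(OMe)(cod)]2, the bipyridine and B2pin2 form a trivalent iridium tris(boryl) complex that cleaves an aromatic C–H bond by oxidative addition to a pentavalent iridium aryl hydride and releases the aryl boronate by C–B reductive elimination, with B2pin2 restoring the tris(boryl) species. The closest known reaction type is the sterically governed iridium-catalysed borylation of 1,3-di- and 1,2,3-trisubstituted arenes at C5, run in one pot with oxidation to the phenol. No ring is closed and no stereocentre is created. The selectivity needed is site selectivity: the crowded iridium centre does not insert next to a substituent, and in 16 every C–H of rings B, D and E, C4–H and C6–H of ring C, and C3–H and C5–H of rings A and F has an ortho oxygen, so only C5–H of ring C and C4–H of rings A and F remain, each flanked by two C–H bonds. Excess B2pin2 should carry all three sites to 17; hydroperoxide then adds to each boron and the aryl group shifts from boron to oxygen at the same carbon, so the three hydroxyls of 18 appear exactly where boron was.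

**Step 11**
Reactants: 18 3,5-bis[3-(4-hydroxy-2,6-dimethoxyphenyl)-2,4,6-trimethoxyphenoxy]-4-(3,4,5-trimethoxyphenoxy)phenol
Product: 19 3,5-bis[2,4,6-trihydroxy-3-(2,4,6-trihydroxyphenyl)phenoxy]-4-(3,4,5-trihydroxyphenoxy)phenol (CNP0279880.0)
Conditions: BBr3 (excess), CH2Cl2, −78 °C to rt, argon; then MeOH, H2O
Reagents that add atoms: none
Why: Lewis-acid ether cleavage: BBr3 complexes each ether oxygen and bromide attacks the methyl carbon (SN2), so all thirteen aryl methyl ethers should be cleaved, while the diaryl ether and biaryl bonds, which offer no sp3 carbon, survive and hydrolysis frees the sixteen phenols.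

**Compound list**
1 | 1,3-bis(methoxymethoxy)benzene | COCOc1cccc(OCOC)c1 | starting material
2 | 2-lithio-1,3-bis(methoxymethoxy)benzene | [Li]c1c(OCOC)cccc1OCOC | intermediate (not isolated)
3 | lithium [2,6-bis(methoxymethoxy)phenyl]trimethoxyborate | [Li+].CO[B-](OC)(OC)c1c(OCOC)cccc1OCOC | intermediate (not isolated)
4 | 2,6-bis(methoxymethoxy)phenol | Oc1c(OCOC)cccc1OCOC | intermediate
5 | 5-iodo-1,2,3-trimethoxybenzene | COc1cc(I)cc(OC)c1OC | starting material
6 | 1,3-bis(methoxymethoxy)-2-(3,4,5-trimethoxyphenoxy)benzene | COCOc1cccc(OCOC)c1Oc1cc(OC)c(OC)c(OC)c1 | intermediate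
7 | 2-(3,4,5-trimethoxyphenoxy)benzene-1,3-diol | Oc1cccc(O)c1Oc1cc(OC)c(OC)c(OC)c1 | intermediate
8 | 3,5-dimethoxybenzaldehyde | COc1cc(OC)cc(C=O)c1 | starting material
9 | 2-fluoro-3,5-dimethoxybenzaldehyde | COc1cc(OC)c(F)c(C=O)c1 | intermediate
10 | 2-bromo-6-fluoro-3,5-dimethoxybenzaldehyde | COc1cc(OC)c(F)c(C=O)c1Br | intermediate
11 | 6,6'-{[2-(3,4,5-trimethoxyphenoxy)-1,3-phenylene]bis(oxy)}bis(2-bromo-3,5-dimethoxybenzaldehyde) | COc1cc(OC)c(Oc2cccc(Oc3c(OC)cc(OC)c(Br)c3C=O)c2Oc2cc(OC)c(OC)c(OC)c2)c(C=O)c1Br | intermediate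
12 | diformate of 13 (a formate ester on each phenol oxygen) | COc1cc(OC)c(Oc2cccc(Oc3c(OC)cc(OC)c(Br)c3OC=O)c2Oc2cc(OC)c(OC)c(OC)c2)c(OC=O)c1Br | intermediate (not isolated)
13 | 6,6'-{[2-(3,4,5-trimethoxyphenoxy)-1,3-phenylene]bis(oxy)}bis(2-bromo-3,5-dimethoxyphenol) | COc1cc(OC)c(Oc2cccc(Oc3c(OC)cc(OC)c(Br)c3O)c2Oc2cc(OC)c(OC)c(OC)c2)c(O)c1Br | intermediate
14 | 1,3-bis(3-bromo-2,4,6-trimethoxyphenoxy)-2-(3,4,5-trimethoxyphenoxy)benzene | COc1cc(OC)c(Oc2cccc(Oc3c(OC)cc(OC)c(Br)c3OC)c2Oc2cc(OC)c(OC)c(OC)c2)c(OC)c1Br | intermediate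
15 | 2,6-dimethoxyphenylboronic acid | COc1cccc(OC)c1B(O)O | starting material
16 | 1,3-bis[3-(2,6-dimethoxyphenyl)-2,4,6-trimethoxyphenoxy]-2-(3,4,5-trimethoxyphenoxy)benzene | c1cc(Oc2c(OC)cc(OC)c(-c3c(OC)cccc3OC)c2OC)c(Oc2cc(OC)c(OC)c(OC)c2)c(Oc2c(OC)cc(OC)c(-c3c(OC)cccc3OC)c2OC)c1 | intermediate (key-step precursor)
17 | tris(pinacol boronate) of 16 (boron on C5 of ring C and C4 of rings A and F) | CC1(C)OB(OC1(C)C)c1cc(Oc2c(OC)cc(OC)c(-c3c(OC)cc(B4OC(C)(C)C(C)(C)O4)cc3OC)c2OC)c(Oc2cc(OC)c(OC)c(OC)c2)c(Oc2c(OC)cc(OC)c(-c3c(OC)cc(B4OC(C)(C)C(C)(C)O4)cc3OC)c2OC)c1 | intermediate (not isolated)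
18 | 3,5-bis[3-(4-hydroxy-2,6-dimethoxyphenyl)-2,4,6-trimethoxyphenoxy]-4-(3,4,5-trimethoxyphenoxy)phenol | Oc1cc(Oc2c(OC)cc(OC)c(-c3c(OC)cc(O)cc3OC)c2OC)c(Oc2cc(OC)c(OC)c(OC)c2)c(Oc2c(OC)cc(OC)c(-c3c(OC)cc(O)cc3OC)c2OC)c1 | intermediate (key-step product)
19 | 3,5-bis[2,4,6-trihydroxy-3-(2,4,6-trihydroxyphenyl)phenoxy]-4-(3,4,5-trihydroxyphenoxy)phenol | Oc1cc(O)c(-c2c(O)cc(O)c(Oc3cc(O)cc(Oc4c(O)cc(O)c(-c5c(O)cc(O)cc5O)c4O)c3Oc3cc(O)c(O)c(O)c3)c2O)c(O)c1 | target

**Totals**
Total steps: 11. Longest linear sequence: 9 steps (steps 1, 2, 3, 6, 7, 8, 9, 10, 11); the ring B/D aldehyde branch (steps 4 and 5) joins at step 6.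

**Steps most likely to fail**

Step 6 (twofold SNAr). The methoxy groups ortho and para to fluorine feed electron density into the C–F carbon, and the second phenoxide is flanked by two aryloxy groups. Substitution may therefore stall after the first ether bond while the aldehyde degrades under forcing conditions.
Fallback: the ether bonds are made last, by copper catalysis, from a complete ring B–A iodide. It sets out from 15 and diol 7 and returns at 16. Suzuki coupling of 15 with purchased 2-bromo-1,3,5-trimethoxybenzene (Pd(OAc)2, SPhos, K3PO4) should give 2,2',4,6,6'-pentamethoxybiphenyl F1. N-Iodosuccinimide should iodinate the free position of the more electron-rich trimethoxy ring to give 3-iodo-2,2',4,6,6'-pentamethoxybiphenyl F2. Twofold Ullmann etherification of 7 with two equivalents of F2 (CuI, picolinic acid, K3PO4, DMSO, 110 °C) should then give 16 directly, bypassing steps 6 to 9.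

Step 9 (twofold tetra-ortho Suzuki coupling). Protodeboronation of 15 may outrun the slow oxidative addition and transmetalation at the electron-rich C–Br bonds between two methoxy groups, so that coupling stops after one biaryl bond or the remaining C–Br bond is reduced.
Fallback: the biaryl bond is formed first on the small, formyl-activated bromide. It sets out from 10 and returns at 16. Coupling of 10 with 15 (Pd(OAc)2, SPhos, anhydrous K3PO4, toluene, 90 °C) should give 2-(2,6-dimethoxyphenyl)-6-fluoro-3,5-dimethoxybenzaldehyde F3. SNAr of diol 7 on two equivalents of F3 (Cs2CO3, DMA) should give the ring A/F-bearing dialdehyde F4. mCPBA oxidation should give the diformate F5, which methanolysis converts to the diphenol F6. Methylation of both phenols with MeI and K2CO3 then gives 16.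

Step 10 (threefold borylation–oxidation). The catalyst may die before the third site of the large, electron-rich substrate has reacted, giving mixtures of partly hydroxylated ethers that are hard to separate.
Fallback: the C4 oxygens of rings A and F are bought, and C–H oxidation is asked of only one site. It sets out from 14 and returns at 19. Suzuki coupling of 14 with two equivalents of purchased 2,4,6-trimethoxyphenylboronic acid under the step 9 conditions should give the pentadecamethyl ether F7, in which only C5–H of ring C is unhindered. A single borylation ([Ir(OMe)(cod)]2, 4,4'-di-tert-butyl-2,2'-bipyridine, B2pin2) should give the mono(pinacol boronate) F8, oxidised without isolation (NaOH, H2O2) to the monophenol F9. BBr3 then cleaves the fifteen methyl ethers to give 19.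

**Further compounds**
F1 | step 6 | 2,2',4,6,6'-pentamethoxybiphenyl | COc1cc(OC)c(-c2c(OC)cccc2OC)c(OC)c1
F2 | step 6 | 3-iodo-2,2',4,6,6'-pentamethoxybiphenyl | COc1cc(OC)c(-c2c(OC)cccc2OC)c(OC)c1I
F3 | step 9 | 2-(2,6-dimethoxyphenyl)-6-fluoro-3,5-dimethoxybenzaldehyde | COc1cc(OC)c(-c2c(OC)cccc2OC)c(C=O)c1F
F4 | step 9 | 6,6'-{[2-(3,4,5-trimethoxyphenoxy)-1,3-phenylene]bis(oxy)}bis[2-(2,6-dimethoxyphenyl)-3,5-dimethoxybenzaldehyde] | COc1cc(OC)c(-c2c(OC)cccc2OC)c(C=O)c1Oc1cccc(Oc2c(OC)cc(OC)c(-c3c(OC)cccc3OC)c2C=O)c1Oc1cc(OC)c(OC)c(OC)c1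
F5 | step 9 | diformate of F6 (a formate ester on each phenol oxygen) | COc1cc(OC)c(-c2c(OC)cccc2OC)c(OC=O)c1Oc1cccc(Oc2c(OC)cc(OC)c(-c3c(OC)cccc3OC)c2OC=O)c1Oc1cc(OC)c(OC)c(OC)c1
F6 | step 9 | 6,6'-{[2-(3,4,5-trimethoxyphenoxy)-1,3-phenylene]bis(oxy)}bis[2-(2,6-dimethoxyphenyl)-3,5-dimethoxyphenol] | COc1cc(OC)c(-c2c(OC)cccc2OC)c(O)c1Oc1cccc(Oc2c(OC)cc(OC)c(-c3c(OC)cccc3OC)c2O)c1Oc1cc(OC)c(OC)c(OC)c1
F7 | step 10 | 1,3-bis[2,4,6-trimethoxy-3-(2,4,6-trimethoxyphenyl)phenoxy]-2-(3,4,5-trimethoxyphenoxy)benzene | c1cc(Oc2c(OC)cc(OC)c(-c3c(OC)cc(OC)cc3OC)c2OC)c(Oc2cc(OC)c(OC)c(OC)c2)c(Oc2c(OC)cc(OC)c(-c3c(OC)cc(OC)cc3OC)c2OC)c1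
F8 | step 10 | mono(pinacol boronate) of F7 (boron on C5 of ring C) | CC1(C)OB(OC1(C)C)c1cc(Oc2c(OC)cc(OC)c(-c3c(OC)cc(OC)cc3OC)c2OC)c(Oc2cc(OC)c(OC)c(OC)c2)c(Oc2c(OC)cc(OC)c(-c3c(OC)cc(OC)cc3OC)c2OC)c1
F9 | step 10 | 3,5-bis[2,4,6-trimethoxy-3-(2,4,6-trimethoxyphenyl)phenoxy]-4-(3,4,5-trimethoxyphenoxy)phenol | Oc1cc(Oc2c(OC)cc(OC)c(-c3c(OC)cc(OC)cc3OC)c2OC)c(Oc2cc(OC)c(OC)c(OC)c2)c(Oc2c(OC)cc(OC)c(-c3c(OC)cc(OC)cc3OC)c2OC)c1
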